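A direct plan would start from marrubiin (A1), dehydrate its 9-OH and cleave the resulting alkene to the hexanor C9 ketone A2, add the lithium acetylide of a separately built ethynyl oxolane A3 to C9, close the spiro oxolanone by a gold-catalysed acyloxy shift and cycloisomerisation, and finish by dehydration of lactol A4 and desilylation (some sixteen steps).
Weak point 1, the excision of the side chain: it would discard six carbons, the furan among them, although the target still holds all twenty carbons of A1, and a five-step chiral fragment would have to buy them back.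
Weak point 2, the acetylide addition to the ketone that lies between a quaternary carbon and a methine: it would put the C9 oxygen on the wrong face, and the gold cascade would then have to invert C9 through an allene whose axis may not relay the configuration, i.e. a stereocentre set wrong and corrected.
Weak point 3, the protecting-group and oxidation-level traffic around the fragment union (two TBS, one TMS, one acetate; acetal to lactol to enol ether): it builds nothing and leaves the acid-labile enol ether to a late dehydration next to a β-alkoxy ketone.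

**Retrosynthetic overview**
The target is marrubenol with O9 added across the furan C13=C16 bond and C12 oxidised: ring D (C13–C14=C15–O–C16H2) is the dearomatised furan of marrubiin, and ring C (O9–C9–C11–C12–C13) is the only ring that has to be closed.
Key disconnection: the O9–C13 bond, made by bromine-induced dearomative spiroetherification of the 3-alkylfuran (Br+ to C16, 9α-OH to C13), with the C16 bromine exchanged for hydrogen in the same flask.
The C12 ketone is installed first by furfurylic C–H oxidation and is carried through the key step as a catalyst-set (12S)-carbinol, a stereocentre absent from the target: it keeps the furan nucleophilic, steers the new spiro centre C13, and is oxidised back afterwards.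
Ring order: rings A and B and the atoms of ring D come intact from marrubiin and ring C closes last; no C–C bond is cut or made, C9 is never touched, and one disiloxane is the only protecting group.

Key step: step 5

Remark: marrubiin (from Marrubium vulgare) is taken as a commercial natural product; labdane numbering is used, α meaning below and β above the decalin plane.

**Step 1**
Reactants: 1 marrubiin
Product: 2 marrubenol (15,16-epoxylabda-13(16),14-diene-6β,9α,19-triol)
Conditions: LiAlH4, THF, 0 °C to reflux; aqueous potassium sodium tartrate work-up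
Reagents that add atoms: none
Why: LiAlH4 reduction of the hindered γ-lactone to the 6β,19-diol touches no stereocentre and leaves the furan and the tertiary 9α-OH alone.

**Step 2**
Reactants: 2 marrubenol
Product: 3 15,16-epoxy-6β,19-[(1,1,3,3-tetraisopropyldisiloxane-1,3-diyl)bis(oxy)]labda-13(16),14-dien-9α-ol
Conditions: (i-Pr2SiCl)2O (1.05 equiv), imidazole (4 equiv), DMF, 0 °C to rt
Reagents that add atoms: 1,3-dichloro-1,1,3,3-tetraisopropyldisiloxane, CC(C)[Si](Cl)(C(C)C)O[Si](Cl)(C(C)C)C(C)C
Why: Cyclic silyl ether formation: the bifunctional chlorosilane should take the primary 19-OH and then close on the 6β-OH, which lies syn-axial to C19 (the pair that marrubiin bridges as a lactone), while the tertiary 9α-OH is too hindered to be silylated, so one reagent masks the two hydroxyls that must outlast the oxidation of O12.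

**Step 3**
Reactants: 3 disiloxane-protected marrubenol
Product: 4 15,16-epoxy-9α-hydroxy-6β,19-[(1,1,3,3-tetraisopropyldisiloxane-1,3-diyl)bis(oxy)]labda-13(16),14-dien-12-one
Conditions: DDQ (2.2 equiv), THF–H2O 9:1, 0 °C to rt
Reagents that add atoms: water, O
Why: DDQ benzylic-type oxidation: hydride abstraction from C12 should give a 3-furylmethyl cation that the ring oxygen stabilises through C16 (the DDQ side-chain oxidation of 3-alkylindoles is the model), water adds at C12, and a second oxidation of the furyl carbinol stops at the 3-acylfuran, which is too electron-poor to react on; no stereocentre is formed.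

**Step 4**
Reactants: 4 3-furyl ketone
Product: 5 (12S)-15,16-epoxy-6β,19-[(1,1,3,3-tetraisopropyldisiloxane-1,3-diyl)bis(oxy)]labda-13(16),14-diene-9α,12-diol
Conditions: RuCl[(S,S)-TsDPEN](p-cymene) (2 mol %), HCO2H–Et3N 5:2, CH2Cl2, rt
Reagents that add atoms: none
Why: Noyori asymmetric transfer hydrogenation of an aryl alkyl ketone, with the 3-furyl group in the aryl role: the (S,S) catalyst should give the (12S)-carbinol (same sense and same CIP pattern as acetophenone to (S)-1-phenylethanol) under catalyst control, since the nearest substrate stereocentre, C9, carries two ring branches of similar size.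

**Step 5**
Reactants: 5 (12S)-furyl carbinol
Product: 7 (12S,13R)-9α,13:15,16-diepoxy-6β,19-[(1,1,3,3-tetraisopropyldisiloxane-1,3-diyl)bis(oxy)]labd-14-en-12-ol, via 16-bromo spiro ether 6 (not isolated)
Conditions: NBS (1.0 equiv), 2,6-lutidine (2 equiv), THF, −78 °C; then Bu3SnH (3 equiv), Et3B (0.3 equiv), air, −78 °C
Reagents that add atoms: none
Why: Proposed new method: N-bromosuccinimide should transfer Br+ to C16, the α-position next to the side chain, because this σ-complex carries its charge on tertiary C13 and on the ring oxygen; the 9α-hydroxyl then adds to C13 and succinimide takes its proton, so the furan of marrubiin becomes the 2,3-dihydrofuran ring D, and Bu3SnH with Et3B and air replaces the anomeric bromine of 6 by hydrogen as a radical at −78 °C (neutral and cold, because a C16 cation or a 12-alkoxide could cleave C12–C13 to a 3-alkoxyfuran). The closest known reaction types are the halo-etherification of 3-substituted indoles (tryptophol to a 3-bromofuroindoline), the bromine-induced oxidative spirocyclisation of 2-furyl alkanols, and tin hydride reduction of glycosyl bromides; the closure at C3 of a furan is the untested part. One ring is closed, ring C, by O9–C13 bond formation in a 5-exo-trig attack on the bromine-activated C13=C16 bond. Of the two new stereocentres C16 is erased in the same flask, and C13 is controlled by the neighbouring (12S)-carbinol: in the envelope transition state each exocyclic arm on C13 eclipses one substituent on C12, the sp3 C16HBr arm should take the side of the C12 hydrogen and the flat C14H arm the side of the hydroxyl, which puts C14 cis to O12 and gives 13R (the enantiomeric catalyst in step 4 would serve if the sense proved opposite). The step needs bromine at C16 and not C15 (secured by the 3-alkyl group), ring closure faster than proton loss to a 16-bromofuran, a 1,2-hydride shift from C12 or a second bromination (secured by the five-membered tether, one equivalent of reagent at −78 °C and the electron-poor, bromine-bearing oxygen of the new enol ether), and an sp3 C12, since a C12 ketone would make the furan an unreactive vinylogous ester. C9 is not touched and keeps its configuration from marrubiin.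

**Step 6**
Reactants: 7 spiro carbinol
Product: 8 (13R)-9α,13:15,16-diepoxy-6β,19-[(1,1,3,3-tetraisopropyldisiloxane-1,3-diyl)bis(oxy)]labd-14-en-12-one
Conditions: Dess–Martin periodinane (1.5 equiv), NaHCO3, CH2Cl2, 0 °C to rt
Reagents that add atoms: none
Why: Dess–Martin oxidation of the only free hydroxyl, under NaHCO3 buffering, returns the C12 ketone and erases the relay stereocentre, the enol ether and the disiloxane being inert and the new ketone then shielding the C13–O9 bond from ionisation.

**Step 7**
Reactants: 8 protected target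
Product: 9 target, (13R)-6β,19-dihydroxy-9α,13:15,16-diepoxylabd-14-en-12-one
Conditions: Bu4NF (3 equiv), AcOH (3 equiv), THF, 0 °C to rt; pH 7 buffer work-up
Reagents that add atoms: none
Why: Fluoride cleavage of the disiloxane, buffered with acetic acid, frees the 6β- and 19-hydroxyls without the acid that would rearomatise or hydrate ring D and without the strong base that could open the β-alkoxy ketone.

**Compound list**
1 | marrubiin (15,16-epoxy-9α-hydroxylabda-13(16),14-dien-19,6β-olide) | C[C@@H]1C[C@@H](O3)[C@H]2[C@@](C)(C3=O)CCC[C@]2(C)[C@@]1(O)CCc1ccoc1 | starting material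
2 | marrubenol (15,16-epoxylabda-13(16),14-diene-6β,9α,19-triol) | C[C@@H]1C[C@@H](O)[C@H]2[C@@](C)(CO)CCC[C@]2(C)[C@@]1(O)CCc1ccoc1 | intermediate
3 | 15,16-epoxy-6β,19-[(1,1,3,3-tetraisopropyldisiloxane-1,3-diyl)bis(oxy)]labda-13(16),14-dien-9α-ol | C[C@@H]1C[C@@H](O3)[C@H]2[C@@](C)(CO[Si](C(C)C)(C(C)C)O[Si]3(C(C)C)C(C)C)CCC[C@]2(C)[C@@]1(O)CCc1ccoc1 | intermediate
4 | 15,16-epoxy-9α-hydroxy-6β,19-[(1,1,3,3-tetraisopropyldisiloxane-1,3-diyl)bis(oxy)]labda-13(16),14-dien-12-one | C[C@@H]1C[C@@H](O3)[C@H]2[C@@](C)(CO[Si](C(C)C)(C(C)C)O[Si]3(C(C)C)C(C)C)CCC[C@]2(C)[C@@]1(O)CC(=O)c1ccoc1 | intermediate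
5 | (12S)-15,16-epoxy-6β,19-[(1,1,3,3-tetraisopropyldisiloxane-1,3-diyl)bis(oxy)]labda-13(16),14-diene-9α,12-diol | C[C@@H]1C[C@@H](O3)[C@H]2[C@@](C)(CO[Si](C(C)C)(C(C)C)O[Si]3(C(C)C)C(C)C)CCC[C@]2(C)[C@@]1(O)C[C@H](O)c1ccoc1 | intermediate
6 | (12S)-16-bromo-9α,13:15,16-diepoxy-6β,19-[(1,1,3,3-tetraisopropyldisiloxane-1,3-diyl)bis(oxy)]labd-14-en-12-ol (C13 as in 7; C16 epimers, left undefined because C16 becomes CH2 in the same flask; not isolated) | C[C@@H]1C[C@@H](O3)[C@H]2[C@@](C)(CO[Si](C(C)C)(C(C)C)O[Si]3(C(C)C)C(C)C)CCC[C@]2(C)[C@@]12C[C@H](O)[C@]1(C=COC1Br)O2 | intermediate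
7 | (12S,13R)-9α,13:15,16-diepoxy-6β,19-[(1,1,3,3-tetraisopropyldisiloxane-1,3-diyl)bis(oxy)]labd-14-en-12-ol | C[C@@H]1C[C@@H](O3)[C@H]2[C@@](C)(CO[Si](C(C)C)(C(C)C)O[Si]3(C(C)C)C(C)C)CCC[C@]2(C)[C@@]12C[C@H](O)[C@]1(C=COC1)O2 | intermediate
8 | (13R)-9α,13:15,16-diepoxy-6β,19-[(1,1,3,3-tetraisopropyldisiloxane-1,3-diyl)bis(oxy)]labd-14-en-12-one | C[C@@H]1C[C@@H](O3)[C@H]2[C@@](C)(CO[Si](C(C)C)(C(C)C)O[Si]3(C(C)C)C(C)C)CCC[C@]2(C)[C@@]12CC(=O)[C@]1(C=COC1)O2 | intermediate
9 | (13R)-6β,19-dihydroxy-9α,13:15,16-diepoxylabd-14-en-12-one | C[C@@H]1C[C@@H](O)[C@H]2[C@@](C)(CO)CCC[C@]2(C)[C@@]12CC(=O)[C@]1(C=COC1)O2 | target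

**Step count and risks**
Total step count: 7. Longest linear sequence: 7 steps (the route is linear from marrubiin).

The three steps most likely to fail:

Step 5 (key step, proposed new method). After bromine transfer the furanium ion may lose the C16 proton (rearomatisation to a 16-bromofuran), shift a hydride from C12, or the new enol ether may be brominated again, each faster than O9 closes on C13; the relay of configuration from C12 to C13 may also be weak. The fallback uses known chemistry, sets out from 5 and comes back at 7. Photo-oxygenation of the 3-alkylfuran with singlet oxygen in the presence of a hindered amine (O2, rose bengal, hν, i-Pr2NEt, CH2Cl2, −78 °C) would give the γ-hydroxybutenolide F1, and NaBH4 would reduce it to the β-substituted butenolide F2. DBU would then induce intramolecular oxa-Michael addition of the 9-OH to C13 to give the spiro lactone F3; the addition is reversible, so the C13 epimers would be separated there and the unwanted one returned to F2. Reduction with i-Bu2AlH at −78 °C would give the lactol F4, and dehydration through the anomeric mesylate (MsCl, Et3N, −40 °C to rt, the hindered 12-OH reacting more slowly) would give the enol ether 7.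

Step 3. DDQ may add to the furan or polymerise it instead of abstracting hydride from C12, the C12 cation may expel the side chain by cleavage of C9–C11 assisted by the 9-OH, or the β-hydroxy ketone 4 may dehydrate or undergo retro-aldol cleavage. The fallback uses known chemistry, sets out from 3 and comes back at 4. Burgess dehydration (a syn elimination; only the C11 hydrogens are syn to the 9α-oxygen) would give the 9(11)-alkene F5. Allylic oxidation of C12, then both allylic and furfurylic, with CrO3·3,5-dimethylpyrazole would give the enone F6. Weitz–Scheffer epoxidation (t-BuOOH, DBU) from the α face, opposite the C10 methyl, would give the 9α,11-epoxy ketone F7, and SmI2 (THF–MeOH, −78 °C) would cleave its C11–O bond to the 9α-hydroxy ketone 4.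

Step 4. Hydride transfer may be slow or poorly selective, because the alkyl branch of the ketone is a bulky neopentyl-type chain with a free tertiary hydroxyl, and the amine may induce retro-aldol loss of the side chain. The fallback sets out from 4 and comes back at 5, with recycling to 4. Unselective Luche reduction (NaBH4, CeCl3·7H2O, MeOH, −40 °C) would be followed by chromatographic separation of 5 from its (12R)-epimer F8, and F8 would be returned to 4 with MnO2 (a 3-furyl carbinol is oxidised like a benzylic alcohol); resolution with recycling thus replaces catalyst control.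

**Further compounds**
F1 | step 5 | (12S)-9α,12,16-trihydroxy-6β,19-[(1,1,3,3-tetraisopropyldisiloxane-1,3-diyl)bis(oxy)]labd-13-en-15,16-olide (C16 epimers) | C[C@@H]1C[C@@H](O3)[C@H]2[C@@](C)(CO[Si](C(C)C)(C(C)C)O[Si]3(C(C)C)C(C)C)CCC[C@]2(C)[C@@]1(O)C[C@H](O)C1=CC(=O)OC1O
F2 | step 5 | (12S)-9α,12-dihydroxy-6β,19-[(1,1,3,3-tetraisopropyldisiloxane-1,3-diyl)bis(oxy)]labd-13-en-15,16-olide | C[C@@H]1C[C@@H](O3)[C@H]2[C@@](C)(CO[Si](C(C)C)(C(C)C)O[Si]3(C(C)C)C(C)C)CCC[C@]2(C)[C@@]1(O)C[C@H](O)C1=CC(=O)OC1
F3 | step 5 | (12S,13R)-9α,13-epoxy-12-hydroxy-6β,19-[(1,1,3,3-tetraisopropyldisiloxane-1,3-diyl)bis(oxy)]labdan-15,16-olide | C[C@@H]1C[C@@H](O3)[C@H]2[C@@](C)(CO[Si](C(C)C)(C(C)C)O[Si]3(C(C)C)C(C)C)CCC[C@]2(C)[C@@]12C[C@H](O)[C@]1(CC(=O)OC1)O2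
F4 | step 5 | (12S,13R)-9α,13:15,16-diepoxy-6β,19-[(1,1,3,3-tetraisopropyldisiloxane-1,3-diyl)bis(oxy)]labdane-12,15-diol (C15 epimers) | C[C@@H]1C[C@@H](O3)[C@H]2[C@@](C)(CO[Si](C(C)C)(C(C)C)O[Si]3(C(C)C)C(C)C)CCC[C@]2(C)[C@@]12C[C@H](O)[C@]1(CC(O)OC1)O2
F5 | step 3 | (9(11)E)-15,16-epoxy-6β,19-[(1,1,3,3-tetraisopropyldisiloxane-1,3-diyl)bis(oxy)]labda-9(11),13(16),14-triene | C[C@@H]1C[C@@H](O3)[C@H]2[C@@](C)(CO[Si](C(C)C)(C(C)C)O[Si]3(C(C)C)C(C)C)CCC[C@]2(C)/C1=C/Cc1ccoc1
F6 | step 3 | (9(11)E)-15,16-epoxy-6β,19-[(1,1,3,3-tetraisopropyldisiloxane-1,3-diyl)bis(oxy)]labda-9(11),13(16),14-trien-12-one | C[C@@H]1C[C@@H](O3)[C@H]2[C@@](C)(CO[Si](C(C)C)(C(C)C)O[Si]3(C(C)C)C(C)C)CCC[C@]2(C)/C1=C/C(=O)c1ccoc1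
F7 | step 3 | 9α,11:15,16-diepoxy-6β,19-[(1,1,3,3-tetraisopropyldisiloxane-1,3-diyl)bis(oxy)]labda-13(16),14-dien-12-one (C11 unassigned; it becomes CH2 in the next operation) | C[C@@H]1C[C@@H](O3)[C@H]2[C@@](C)(CO[Si](C(C)C)(C(C)C)O[Si]3(C(C)C)C(C)C)CCC[C@]2(C)[C@@]1(O2)C2C(=O)c1ccoc1
F8 | step 4 | (12R)-15,16-epoxy-6β,19-[(1,1,3,3-tetraisopropyldisiloxane-1,3-diyl)bis(oxy)]labda-13(16),14-diene-9α,12-diol | C[C@@H]1C[C@@H](O3)[C@H]2[C@@](C)(CO[Si](C(C)C)(C(C)C)O[Si]3(C(C)C)C(C)C)CCC[C@]2(C)[C@@]1(O)C[C@@H](O)c1ccoc1
A1 | direct plan | marrubiin | C[C@@H]1C[C@@H](O3)[C@H]2[C@@](C)(C3=O)CCC[C@]2(C)[C@@]1(O)CCc1ccoc1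
A2 | direct plan | 6β,19-bis(tert-butyldimethylsilyloxy)-11,12,13,14,15,16-hexanorlabdan-9-one | C[C@@H]1C[C@@H](O[Si](C)(C)C(C)(C)C)[C@H]2[C@@](C)(CO[Si](C)(C)C(C)(C)C)CCC[C@]2(C)C1=O
A3 | direct plan | (3S)-3-ethynyl-5-methoxy-3-(trimethylsilyloxy)oxolane (C5 anomers) | C#C[C@@]1(O[Si](C)(C)C)CC(OC)OC1
A4 | direct plan | (13R)-6β,19-bis(tert-butyldimethylsilyloxy)-15-hydroxy-9α,13:15,16-diepoxylabdan-12-one (lactol) | C[C@@H]1C[C@@H](O[Si](C)(C)C(C)(C)C)[C@H]2[C@@](C)(CO[Si](C)(C)C(C)(C)C)CCC[C@]2(C)[C@@]12CC(=O)[C@]1(CC(O)OC1)O2
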